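**Plan**
1. Retrosynthesis: first the benzyl ether O–CH2Ph is cut, then both bonds of the dihydropyran ring of the spirochroman, C4–C3 (ArCH2–CH2) and O1–C2 (aryl O–spiro C), in a retro oxa-[4+2]; last the ArCH2 carbon (formaldehyde), the formyl and the isovaleryl carbons come off phloroglucinol.
2. Enabling feature: the ring O1–C8a–C4a–C4–C3–C2 is a 2,2-dialkylchroman. C2 and C3 are the two carbons of the exocyclic C=CH2 of β-pinene, and O1–C8a–C4a–C4 is an ortho-quinone methide of a phenol with a free ortho CH.
3. Forward: phloroglucinol → isovaleryl ketone → para allyl ether → aldehyde → benzyl ether on the hydroxyl next to the ketone → allyl off. The quinone methide from formaldehyde then closes the pyran ring onto the intact pinane bicycle, and debenzylation ends the route.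
4. Regiochemistry (ring oxygen next to the formyl carbon, isovaleryl between two hydroxyls): the benzyl group blocks the other ortho oxygen during ring closure.
5. Stereochemistry: the two bridgeheads come unchanged from (1S,5S)-(−)-β-pinene; the spiro centre is set by cycloaddition on the alkene face anti to the gem-dimethyl bridge.

Key step: step 6

Remark: levorotatory β-pinene is taken as the (1S,5S) enantiomer, whose bridgehead centres map onto the target without change; formaldehyde is used as its 37% aqueous solution.

**Step 1**
Reactants: 1 phloroglucinol; 2 isovaleryl chloride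
Product: 3 phlorisovalerophenone (3-methyl-1-(2,4,6-trihydroxyphenyl)butan-1-one)
Conditions: AlCl3 (3 equiv), PhNO2, rt to 60 °C; then ice, aq. HCl
Reagents that add atoms: isovaleryl chloride 2, CC(C)CC(=O)Cl
Why: Friedel–Crafts acylation of the threefold activated ring; the first acyl group, chelated to aluminium, deactivates the ring, so mono-acylation should prevail.

**Step 2**
Reactants: 3 phlorisovalerophenone; 4 allyl bromide
Product: 5 1-[2,6-dihydroxy-4-(prop-2-enyloxy)phenyl]-3-methylbutan-1-one
Conditions: allyl bromide (1.05 equiv), K2CO3 (1.1 equiv), acetone, rt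
Reagents that add atoms: allyl bromide 4, C=CCBr
Why: Williamson etherification; the hydroxyl para to the ketone is the most acidic and is not tied to the carbonyl by a hydrogen bond, so it should be alkylated first, and the product stays symmetric.

**Step 3**
Reactants: 5 the para allyl ether; 6 N,N-dimethylformamide
Product: 7 2,4-dihydroxy-3-(3-methylbutanoyl)-6-(prop-2-enyloxy)benzaldehyde
Conditions: POCl3 (1.3 equiv), DMF (3 equiv), EtOAc, 0 °C to rt; then H2O, NaOAc, 50 °C
Reagents that add atoms: N,N-dimethylformamide 6, CN(C)C=O (formyl carbon); water, O (formyl oxygen)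
Why: Vilsmeier–Haack formylation of an acylphloroglucinol ether; the two free ring positions are equivalent, so only one aldehyde can form, and the first formyl group deactivates the ring against a second attack.

**Step 4**
Reactants: 7 the aldehyde; 8 benzyl bromide
Product: 9 4-(benzyloxy)-2-hydroxy-3-(3-methylbutanoyl)-6-(prop-2-enyloxy)benzaldehyde
Conditions: BnBr (1.1 equiv), K2CO3 (1.2 equiv), DMF, rt to 50 °C
Reagents that add atoms: benzyl bromide 8, BrCc1ccccc1
Why: Williamson etherification; the hydroxyl between the two carbonyl groups is chelated on both sides and shielded, so the benzyl group should go to the outer hydroxyl (para to the aldehyde, next to the ketone), the oxygen that must stay out of the ring closure.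

**Step 5**
Reactants: 9 the benzyl allyl bis-ether
Product: 10 4-(benzyloxy)-2,6-dihydroxy-3-(3-methylbutanoyl)benzaldehyde
Conditions: Pd(PPh3)4 (5 mol%), morpholine (5 equiv), THF, rt; aq. HCl wash
Reagents that add atoms: none
Why: Tsuji–Trost deallylation; zerovalent palladium ionises the allyl aryl ether (a good phenoxide leaving group ortho to the aldehyde) and morpholine takes up the allyl unit, while the benzyl ether, aldehyde and ketone are inert.

**Step 6**
Reactants: 10 the benzyl-protected formyl isovaleryl phloroglucinol; 11 formaldehyde; 12 (−)-β-pinene ((1S,5S)-6,6-dimethyl-2-methylidenebicyclo[3.1.1]heptane)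
Product: 15 5'-O-benzyl euglobal G3, via hydroxymethyl phenol 13 (not isolated), via ortho-quinone methide 14 (not isolated)
Conditions: aq. CH2O (37%, 1.5 equiv), 12 (5 equiv), NaOAc (2 equiv), AcOH, 80 °C
Reagents that add atoms: formaldehyde 11, C=O (its carbon only); (−)-β-pinene 12, C=C1CC[C@H]2C[C@@H]1C2(C)C
Why: Acetate-buffered hydroxymethylation of the only free ring carbon of 10 (Knoevenagel type) and loss of water should give the electron-poor ortho-quinone methide 14, whose CH2=C–C=O unit is the heterodiene of an inverse-electron-demand oxa-Diels–Alder reaction with the exocyclic alkene of 12; the closest known reaction type is the Knoevenagel/hetero-Diels–Alder coupling of formyl- and acylphloroglucinols with aldehydes and terpene alkenes. The dihydropyran ring closes by an intermolecular [4+2] cycloaddition that forms the ArCH2–CH2 bond and the O–C(spiro) bond in one event, the carbon–carbon bond running ahead so that oxygen ends on the more substituted alkene carbon. The spiro centre is set by approach of 14 to the alkene face anti to the gem-dimethyl bridge (the face of the CH2 bridge), which places the ring oxygen anti and the new CH2 syn to that bridge; the two bridgehead centres come unchanged from (1S,5S)-12. The step needs selectivity between the two phenol oxygens ortho to the methide carbon, and the benzyl ether on the oxygen next to the ketone secures it, since only the oxygen next to the formyl carbon can become the carbonyl of the quinone methide. The excess of 12 and the acetate buffer should hold back methylene-bridged dimers and cationic rearrangement of the strained pinane.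

**Step 7**
Reactants: 15 5'-O-benzyl euglobal G3
Product: 16 euglobal G3
Conditions: H2 (1 atm), 10% Pd/C, EtOAc, rt, stopped after one equivalent of H2
Reagents that add atoms: none
Why: Hydrogenolysis of the benzyl aryl ether; no stereocentre is touched, and the chelated, electron-rich aldehyde and ketone are poor substrates for Pd/C under these conditions.

**Compound list**
1 | phloroglucinol (benzene-1,3,5-triol) | Oc1cc(O)cc(O)c1 | starting material
2 | isovaleryl chloride (3-methylbutanoyl chloride) | CC(C)CC(=O)Cl | starting material
3 | phlorisovalerophenone (3-methyl-1-(2,4,6-trihydroxyphenyl)butan-1-one) | CC(C)CC(=O)c1c(O)cc(O)cc1O | intermediate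
4 | allyl bromide (3-bromoprop-1-ene) | C=CCBr | starting material
5 | 1-[2,6-dihydroxy-4-(prop-2-enyloxy)phenyl]-3-methylbutan-1-one | CC(C)CC(=O)c1c(O)cc(OCC=C)cc1O | intermediate
6 | N,N-dimethylformamide | CN(C)C=O | starting material
7 | 2,4-dihydroxy-3-(3-methylbutanoyl)-6-(prop-2-enyloxy)benzaldehyde | CC(C)CC(=O)c1c(O)c(C=O)c(OCC=C)cc1O | intermediate
8 | benzyl bromide | BrCc1ccccc1 | starting material
9 | 4-(benzyloxy)-2-hydroxy-3-(3-methylbutanoyl)-6-(prop-2-enyloxy)benzaldehyde | CC(C)CC(=O)c1c(O)c(C=O)c(OCC=C)cc1OCc1ccccc1 | intermediate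
10 | 4-(benzyloxy)-2,6-dihydroxy-3-(3-methylbutanoyl)benzaldehyde | CC(C)CC(=O)c1c(O)c(C=O)c(O)cc1OCc1ccccc1 | intermediate
11 | formaldehyde | C=O | starting material
12 | (−)-β-pinene, (1S,5S)-6,6-dimethyl-2-methylidenebicyclo[3.1.1]heptane | C=C1CC[C@H]2C[C@@H]1C2(C)C | starting material
13 | 4-(benzyloxy)-2,6-dihydroxy-5-(hydroxymethyl)-3-(3-methylbutanoyl)benzaldehyde | CC(C)CC(=O)c1c(O)c(C=O)c(O)c(CO)c1OCc1ccccc1 | intermediate (not isolated)
14 | ortho-quinone methide, 4-(benzyloxy)-2-hydroxy-5-methylidene-3-(3-methylbutanoyl)-6-oxocyclohexa-1,3-diene-1-carbaldehyde | C=C1C(=O)C(C=O)=C(O)C(C(=O)CC(C)C)=C1OCc1ccccc1 | intermediate (not isolated)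
15 | 5'-O-benzyl euglobal G3, (1R,2R,5S)-5'-(benzyloxy)-7'-hydroxy-6,6-dimethyl-6'-(3-methylbutanoyl)-3',4'-dihydrospiro[bicyclo[3.1.1]heptane-2,2'-chromene]-8'-carbaldehyde; ring oxygen anti to the gem-dimethyl bridge | CC(C)CC(=O)c1c(O)c(C=O)c2c(c1OCc1ccccc1)CC[C@@]1(CC[C@H]3C[C@@H]1C3(C)C)O2 | intermediate
16 | euglobal G3, (1R,2R,5S)-5',7'-dihydroxy-6,6-dimethyl-6'-(3-methylbutanoyl)-3',4'-dihydrospiro[bicyclo[3.1.1]heptane-2,2'-chromene]-8'-carbaldehyde; ring oxygen anti to the gem-dimethyl bridge | CC(C)CC(=O)c1c(O)c(C=O)c2c(c1O)CC[C@@]1(CC[C@H]3C[C@@H]1C3(C)C)O2 | target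

**Step count and risks**
Total step count: 7. Longest linear sequence: 7 steps (1 to 16); 12 enters in step 6.

Steps most likely to fail:

- **Step 6.** The quinone methide may be consumed by unreacted phenol to give methylene-bridged dimers. Formaldehyde may add to the pinene alkene in a Prins reaction. The acidic medium may also isomerise the pinene or open the cyclobutane before the oxygen closes the ring. Fallback: the quinone methide is released from an isolated precursor under neutral conditions with no free formaldehyde. Setting out from 10, a Mannich reaction with morpholine and formaldehyde 11 (EtOH, rt) should give 4-(benzyloxy)-2,6-dihydroxy-3-(3-methylbutanoyl)-5-(morpholin-4-ylmethyl)benzaldehyde F1. Heating F1 with an excess of 12 in toluene at 110 °C should expel morpholine, pass through 14 and come back to the route at 15.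

- **Step 7.** The formyl group may be reduced further (to hydroxymethyl or methyl) in competition with cleavage of the hindered benzyl ether. Fallback: a photolabile ether replaces the benzyl ether, so that no reducing agent meets the aldehyde. Setting out from 7, alkylation with 2-nitrobenzyl bromide ([O-][N+](=O)c1ccccc1CBr) and K2CO3 in DMF should give 2-hydroxy-3-(3-methylbutanoyl)-4-[(2-nitrophenyl)methoxy]-6-(prop-2-enyloxy)benzaldehyde F2. Pd(PPh3)4 and morpholine should then give 2,6-dihydroxy-3-(3-methylbutanoyl)-4-[(2-nitrophenyl)methoxy]benzaldehyde F3. Under the conditions of step 6 with 11 and 12, F3 should pass through 2,6-dihydroxy-5-(hydroxymethyl)-3-(3-methylbutanoyl)-4-[(2-nitrophenyl)methoxy]benzaldehyde F4 and the quinone methide 2-hydroxy-5-methylidene-3-(3-methylbutanoyl)-4-[(2-nitrophenyl)methoxy]-6-oxocyclohexa-1,3-diene-1-carbaldehyde F5 to the 5'-O-(2-nitrobenzyl) ether of euglobal G3 F6. Irradiation of F6 at 365 nm (MeCN/H2O, semicarbazide as scavenger) should come back to the route at 16.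

- **Step 2.** Site selectivity may be lost by further allylation at the ortho hydroxyls and by C-allylation of the ambident phenoxide. Fallback: a Mitsunobu etherification, which runs without a free phenoxide and engages the most acidic (para) hydroxyl. Setting out from 3, allyl alcohol, PPh3 and diisopropyl azodicarboxylate in THF at 0 °C should come back to the route at 5; no new compound arises (F0).

**Further compounds**
F0 | step 2 | none | none
F1 | step 6 | 4-(benzyloxy)-2,6-dihydroxy-3-(3-methylbutanoyl)-5-(morpholin-4-ylmethyl)benzaldehyde | CC(C)CC(=O)c1c(O)c(C=O)c(O)c(CN2CCOCC2)c1OCc1ccccc1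
F2 | step 7 | 2-hydroxy-3-(3-methylbutanoyl)-4-[(2-nitrophenyl)methoxy]-6-(prop-2-enyloxy)benzaldehyde | CC(C)CC(=O)c1c(O)c(C=O)c(OCC=C)cc1OCc1ccccc1[N+](=O)[O-]
F3 | step 7 | 2,6-dihydroxy-3-(3-methylbutanoyl)-4-[(2-nitrophenyl)methoxy]benzaldehyde | CC(C)CC(=O)c1c(O)c(C=O)c(O)cc1OCc1ccccc1[N+](=O)[O-]
F4 | step 7 | 2,6-dihydroxy-5-(hydroxymethyl)-3-(3-methylbutanoyl)-4-[(2-nitrophenyl)methoxy]benzaldehyde | CC(C)CC(=O)c1c(O)c(C=O)c(O)c(CO)c1OCc1ccccc1[N+](=O)[O-]
F5 | step 7 | 2-hydroxy-5-methylidene-3-(3-methylbutanoyl)-4-[(2-nitrophenyl)methoxy]-6-oxocyclohexa-1,3-diene-1-carbaldehyde | C=C1C(=O)C(C=O)=C(O)C(C(=O)CC(C)C)=C1OCc1ccccc1[N+](=O)[O-]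
F6 | step 7 | 5'-O-(2-nitrobenzyl) ether of euglobal G3, (1R,2R,5S) spiro configuration as in 16 | CC(C)CC(=O)c1c(O)c(C=O)c2c(c1OCc1ccccc1[N+](=O)[O-])CC[C@@]1(CC[C@H]3C[C@@H]1C3(C)C)O2
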